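All runs are simulated for substances that don't exist, noise included.

the same everywhere: J 1.9 mM
- south: D 0.038 M; Z 0.114 M; temperature 75 °C; run made earlier
- north-west: D 0.019 M; Z 0.114 M; temperature 90 °C; run made earlier
- west: D 0.028 M; Z 0.114 M; temperature 75 °C; run made earlier
- Sunday's: D 0.038 M (in portions, 5, over 4.0 d); Z 0.114 M; temperature 90 °C; first portion at the start, last at 4.0 d; time 5.0 d
- Saturday's: D 0.038 M (fed, over 4.0 d); Z 0.114 M; temperature 90 °C; all else is in the flask from the start; the feed brings no volume worth counting; time 5.0 d
- Wednesday's: D 0.038 M; Z 0.114 M (fed, over 4.0 d); the addition at 70 °C, then warmed to 90 °C; the feed brings no volume worth counting; time 5.0 d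
- Monday's: D 0.038 M; Z 0.114 M; temperature 90 °C; everything together at the start; time 5.0 d

| run | time / d | E / % |
|---|---|---|
| south | 0.500 | 10.0 |
| south | 0.833 | 15.7 |
| south | 1.67 | 27.4 |
| south | 4.00 | 49.4 |
| south | 6.00 | 60.2 |
| north-west | 0.250 | 19.5 |
| north-west | 0.833 | 44.0 |
| north-west | 1.25 | 54.1 |
| north-west | 2.00 | 61.5 |
| north-west | 3.00 | 64.6 |
| west | 0.500 | 12.2 |
| west | 1.67 | 33.1 |
| west | 2.50 | 42.6 |
| west | 4.00 | 55.8 |
| west | 6.00 | 64.6 |

(each reading ± 0.5 percentage points)

- the analysis behind the earlier runs scatters by 0.5 percentage points, standard deviation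

1. the flask with the highest amount of E, in percent of the D charged ("all alike" if they lie within 1.5 percentage points) (Sunday's / Saturday's / Wednesday's / Monday's / all alike)
2. final E, as a percentage of the D charged, in Sunday's
3. final E, as a percentage of the D charged, in Saturday's
4. final E, as a percentage of the D charged, in Wednesday's
5. final E, as a percentage of the D charged, in Monday's

The vessel on the bench is Saturday's: J and Z stand in it from the start at 90 °C, and D comes in steadily over 4.0 d. Leave the feed and the bath alone until 5.0 d, since the reckoning below holds for that course.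

My reckoning starts from the north-west run. Its last slopes, read with their scatter, fall from 0.0987 /d to 0.0310 /d of the charge. In logarithms this gives the decade time, the time in which the gap below E's ceiling shrinks by one power of ten:

decade time = 1.74 d

gap kept per day = 0.266

ceiling = 65.7%

time constant = 0.756 d

That time constant is shorter than the feed, so Saturday's should trail the feed by a steady lag. The unfinished share of the charge is then:

end of feed: 18.8%

one day later: 5.01%

final E = ceiling × (finished share) = 62.4%

The forecast differs: 19% for Saturday's (12% to 34%), 25% for Sunday's, 52% for Wednesday's, 62% for Monday's, with Monday's highest, on the ground that “Slow D feeding starves the catalyst”.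

    D + J ⇌ J + X (K = 0.330, k = 791 /M/h, Ea = 65.0 kJ/mol, ΔH = −4.00 kJ/mol)
    J + X ⇌ Q (K = 260 /M, k = 2630 /M/h, Ea = 68.0 kJ/mol, ΔH = −34.0 kJ/mol)
    Z + Q → J + E (k = 7.90 /M/h, Ea = 87.0 kJ/mol)
    E + J ⇌ L + J, rate k4*[J]*[E] forward; the back reaction follows from the equilibrium constant (K = 0.526, k = 121 /M/h, Ea = 67.0 kJ/mol, ΔH = 8.00 kJ/mol)
    (constants at 90 °C)

Saturday's ends at 62.1%; at 4.00 d its E and L leave 19.9% of the charge unfinished, beside the reckoned 18.8%. Sunday's 5 portions, a day apart, each keep the same daily factor:

unfinished = 7.25%, so E = 61.0%

Sunday's ends at 60.5%. Monday's reaches 65.4% and Wednesday's 48.7%. The return of L to E is the largest single effect on that lead of 17 percentage points: without it, the lead is −12 points.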